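**Retrosynthetic overview**
1. Structural feature: C8 of ring A carries the quaternary carbon of the C(CH3)2CH=CH2 group. This leaves C4a as the only hydrogen-bearing carbon beside C8a–O1, and C4a is ortho to O1 and O5 and para to O7. A ring C closure through C4–C4a can therefore only give the 8-substituted chromenone.
2. Target ⇒ 3-hydroxy tri-O-benzyl flavone (debenzylation) ⇒ 5,7,4′-tri-O-benzyl-8-(1,1-dimethylallyl)flavone (C3–O by lithiation, borylation, oxidation) ⇒ (Z)-3-aryloxy-3-arylacrylic acid (C4–C4a, intramolecular Friedel–Crafts acylation).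
3. Acid ⇒ 3,5-bis(benzyloxy)-2-(1,1-dimethylallyl)phenol + methyl 3-[4-(benzyloxy)phenyl]propiolate (O1–C2 by oxa-Michael addition, then saponification).
4. Phenol ⇒ prenyl ether of 3,5-bis(benzyloxy)phenol (aryl–C bond at the future C8 by aromatic Claisen rearrangement). Propiolate ⇒ aryl acetylene + methyl chloroformate.
5. Rings A and B are bought as arenes, and ring C is the only ring made (step 6). The target has no stereocentre.

Key step: step 6

Assumption: O5, O7 and O4′ are carried as benzyl ethers, because cleaving three aryl methyl ethers would need conditions that a 1,1-dimethylallyl group next to a free 7-OH is unlikely to survive; 1 and 6 are taken as catalogue compounds.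

Step 1
Reactants: 1 3,5-bis(benzyloxy)phenol; 2 1-bromo-3-methylbut-2-ene (prenyl bromide)
Product: 3 1,3-bis(benzyloxy)-5-[(3-methylbut-2-en-1-yl)oxy]benzene
Conditions: K2CO3, acetone, reflux
Reagents that add atoms: none
Why: Williamson ether synthesis: the phenoxide formed with K2CO3 displaces bromide from the primary allylic carbon (SN2) through oxygen, and no other group in 1 reacts.

Step 2
Reactants: 3 1,3-bis(benzyloxy)-5-[(3-methylbut-2-en-1-yl)oxy]benzene
Product: 5 3,5-bis(benzyloxy)-2-(2-methylbut-3-en-2-yl)phenol, via ortho-dienone 4 (not isolated)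
Conditions: PhNEt2, 190 °C, Ar
Reagents that add atoms: none
Why: Aromatic Claisen rearrangement: the [3,3] shift inverts the prenyl unit and bonds its tertiary carbon to one of the two equivalent ortho carbons, which sets the quaternary carbon beside the future O1, and the basic solvent speeds enolisation of dienone 4 so that the Cope shift to the para carbon is outrun.

Step 3
Reactants: 6 1-(benzyloxy)-4-ethynylbenzene; 7 methyl chloroformate
Product: 9 methyl 3-[4-(benzyloxy)phenyl]prop-2-ynoate, via lithium acetylide 8 (not isolated)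
Conditions: n-BuLi, THF, −78 °C; then ClCO2Me, −78 → 0 °C
Reagents that add atoms: none
Why: Acylation of a metal acetylide: n-BuLi removes only the terminal alkyne C–H at −78 °C, and acetylide 8 displaces chloride from the chloroformate by addition–elimination.

Step 4
Reactants: 5 3,5-bis(benzyloxy)-2-(2-methylbut-3-en-2-yl)phenol; 9 methyl 3-[4-(benzyloxy)phenyl]prop-2-ynoate
Product: 10 methyl (Z)-3-[3,5-bis(benzyloxy)-2-(2-methylbut-3-en-2-yl)phenoxy]-3-[4-(benzyloxy)phenyl]prop-2-enoate
Conditions: Cs2CO3 (0.3 equiv), DMF, 80–100 °C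
Reagents that add atoms: none
Why: Oxa-Michael addition of a phenoxide to an arylpropiolate (first stage of the Ruhemann flavone synthesis): the cesium phenoxide attacks the β-carbon through oxygen in DMF, anti protonation places OAr and CO2Me cis (Z), and any E isomer can be carried on because step 6 erases the geometry.

Step 5
Reactants: 10 methyl (Z)-3-[3,5-bis(benzyloxy)-2-(2-methylbut-3-en-2-yl)phenoxy]-3-[4-(benzyloxy)phenyl]prop-2-enoate
Product: 11 (Z)-3-[3,5-bis(benzyloxy)-2-(2-methylbut-3-en-2-yl)phenoxy]-3-[4-(benzyloxy)phenyl]prop-2-enoic acid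
Conditions: LiOH, THF–MeOH–H2O, 40 °C; then 1 M HCl to pH 3, 0 °C
Reagents that add atoms: lithium hydroxide, [Li+].[OH-]
Why: Ester saponification by acyl–oxygen cleavage: hydroxide attacks the unhindered ester carbonyl faster than the doubly substituted, donor-deactivated β-carbon, and the brief cold acidification spares the enol ether and the vinyl group.

Step 6
Reactants: 11 (Z)-3-[3,5-bis(benzyloxy)-2-(2-methylbut-3-en-2-yl)phenoxy]-3-[4-(benzyloxy)phenyl]prop-2-enoic acid
Product: 13 5,7-bis(benzyloxy)-2-[4-(benzyloxy)phenyl]-8-(2-methylbut-3-en-2-yl)-4H-chromen-4-one, via mixed trifluoroacetic anhydride 12 (not isolated)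
Conditions: (CF3CO)2O (1.5 equiv), CH2Cl2 (0.02 M), 0 °C → rt; cold aq. NaHCO3 quench
Reagents that add atoms: none
Why: (CF3CO)2O turns acid 11 into mixed anhydride 12, whose ionisation gives an acylium ion stabilised as a ketene–oxocarbenium hybrid by the aryloxy oxygen and the 4-benzyloxyphenyl group; this electrophile attacks C4a, and loss of H+ from the arenium ion forms the C4–C4a bond and the chromen-4-one. The reaction type is an intramolecular Friedel–Crafts acylation, and the closest known case is the ring closure of 3-aryloxycinnamic acids to flavones in the second stage of the Ruhemann synthesis, run here with an aprotic activator in place of a mineral acid. Ring C closes as a six-membered ring in the 6-exo mode at the acyl carbon (exo-trig on 12, exo-dig on the free acylium ion), with the C4a–C8a bond of ring A inside the new ring. No stereocentre is formed, and the alkene geometry does not limit closure, because the C2–C3 bond has single-bond character in the cation, so that E and Z material converge on 13. Regioselectivity is needed between the two carbons ortho to O1 and is secured by the substrate: C8 is blocked by the quaternary carbon, whereas C4a carries hydrogen and is ortho to O1 and O5 and para to O7. Chemoselectivity over the vinyl group, the benzyl ethers and C6 rests on the dilution, the low temperature, the small excess of anhydride and the fact that the only acid present is two equivalents of CF3CO2H, which should not protonate a monosubstituted alkene under these conditions.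

Step 7
Reactants: 13 5,7-bis(benzyloxy)-2-[4-(benzyloxy)phenyl]-8-(2-methylbut-3-en-2-yl)-4H-chromen-4-one
Product: 16 5,7-bis(benzyloxy)-2-[4-(benzyloxy)phenyl]-3-hydroxy-8-(2-methylbut-3-en-2-yl)-4H-chromen-4-one, via 3-lithioflavone 14 (not isolated), via dimethyl flavon-3-ylboronate 15 (not isolated)
Conditions: LiN(iPr)2 (1.3 equiv), THF, −78 °C; B(OMe)3, −78 → 0 °C; AcOH, 30% H2O2, 0 °C → rt
Reagents that add atoms: hydrogen peroxide, OO
Why: Carbonyl-assisted C3 lithiation of a flavone followed by borylation and boronate oxidation, a known way from flavones to flavonols: LiN(iPr)2 removes the only acidic C–H, B(OMe)3 traps 14 before ring opening can set in, and the 1,2-shift from boron to oxygen puts the hydroxyl on C3 without touching the vinyl group or the benzyl ethers.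

Step 8
Reactants: 16 5,7-bis(benzyloxy)-2-[4-(benzyloxy)phenyl]-3-hydroxy-8-(2-methylbut-3-en-2-yl)-4H-chromen-4-one
Product: 17 3,5,7-trihydroxy-2-(4-hydroxyphenyl)-8-(2-methylbut-3-en-2-yl)-4H-chromen-4-one (target)
Conditions: BCl3 (8 equiv), C6HMe5 (10 equiv), CH2Cl2, −78 °C; MeOH–CHCl3 quench at −78 °C, pH 7 buffer wash
Reagents that add atoms: none
Why: Lewis-acid debenzylation of aryl benzyl ethers with a cation scavenger: BCl3 binds each ether oxygen (helped at O5 by chelation to the C4 carbonyl), the benzyl groups pass to pentamethylbenzene by Friedel–Crafts alkylation, and at −78 °C the monosubstituted alkene should be neither protonated nor attacked by the freed 7-OH.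

**Compound list**
1 | 3,5-bis(benzyloxy)phenol | Oc1cc(OCc2ccccc2)cc(OCc2ccccc2)c1 | starting material
2 | 1-bromo-3-methylbut-2-ene (prenyl bromide) | CC(C)=CCBr | starting material
3 | 1,3-bis(benzyloxy)-5-[(3-methylbut-2-en-1-yl)oxy]benzene | CC(C)=CCOc1cc(OCc2ccccc2)cc(OCc2ccccc2)c1 | intermediate
4 | 3,5-bis(benzyloxy)-6-(2-methylbut-3-en-2-yl)cyclohexa-2,4-dien-1-one (ortho-dienone, racemic, transient) | O=C1C=C(OCc2ccccc2)C=C(OCc2ccccc2)C1C(C)(C)C=C | intermediate
5 | 3,5-bis(benzyloxy)-2-(2-methylbut-3-en-2-yl)phenol | C=CC(C)(C)c1c(O)cc(OCc2ccccc2)cc1OCc1ccccc1 | intermediate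
6 | 1-(benzyloxy)-4-ethynylbenzene | C#Cc1ccc(OCc2ccccc2)cc1 | starting material
7 | methyl chloroformate | COC(=O)Cl | starting material
8 | lithium [4-(benzyloxy)phenyl]acetylide | [Li]C#Cc1ccc(OCc2ccccc2)cc1 | intermediate
9 | methyl 3-[4-(benzyloxy)phenyl]prop-2-ynoate | COC(=O)C#Cc1ccc(OCc2ccccc2)cc1 | intermediate
10 | methyl (Z)-3-[3,5-bis(benzyloxy)-2-(2-methylbut-3-en-2-yl)phenoxy]-3-[4-(benzyloxy)phenyl]prop-2-enoate | COC(=O)/C=C(/c1ccc(OCc2ccccc2)cc1)Oc1cc(OCc2ccccc2)cc(OCc2ccccc2)c1C(C)(C)C=C | intermediate
11 | (Z)-3-[3,5-bis(benzyloxy)-2-(2-methylbut-3-en-2-yl)phenoxy]-3-[4-(benzyloxy)phenyl]prop-2-enoic acid | O=C(O)/C=C(/c1ccc(OCc2ccccc2)cc1)Oc1cc(OCc2ccccc2)cc(OCc2ccccc2)c1C(C)(C)C=C | intermediate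
12 | (Z)-3-[3,5-bis(benzyloxy)-2-(2-methylbut-3-en-2-yl)phenoxy]-3-[4-(benzyloxy)phenyl]prop-2-enoic trifluoroacetic anhydride | O=C(OC(=O)C(F)(F)F)/C=C(/c1ccc(OCc2ccccc2)cc1)Oc1cc(OCc2ccccc2)cc(OCc2ccccc2)c1C(C)(C)C=C | intermediate
13 | 5,7-bis(benzyloxy)-2-[4-(benzyloxy)phenyl]-8-(2-methylbut-3-en-2-yl)-4H-chromen-4-one | C=CC(C)(C)c1c(OCc2ccccc2)cc(OCc2ccccc2)c2c(=O)cc(-c3ccc(OCc4ccccc4)cc3)oc12 | intermediate
14 | 5,7-bis(benzyloxy)-2-[4-(benzyloxy)phenyl]-3-lithio-8-(2-methylbut-3-en-2-yl)-4H-chromen-4-one | [Li]c1c(-c2ccc(OCc3ccccc3)cc2)oc2c(C(C)(C)C=C)c(OCc3ccccc3)cc(OCc3ccccc3)c2c1=O | intermediate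
15 | dimethyl {5,7-bis(benzyloxy)-2-[4-(benzyloxy)phenyl]-8-(2-methylbut-3-en-2-yl)-4-oxo-4H-chromen-3-yl}boronate | COB(OC)c1c(-c2ccc(OCc3ccccc3)cc2)oc2c(C(C)(C)C=C)c(OCc3ccccc3)cc(OCc3ccccc3)c2c1=O | intermediate
16 | 5,7-bis(benzyloxy)-2-[4-(benzyloxy)phenyl]-3-hydroxy-8-(2-methylbut-3-en-2-yl)-4H-chromen-4-one | C=CC(C)(C)c1c(OCc2ccccc2)cc(OCc2ccccc2)c2c(=O)c(O)c(-c3ccc(OCc4ccccc4)cc3)oc12 | intermediate
17 | 3,5,7-trihydroxy-2-(4-hydroxyphenyl)-8-(2-methylbut-3-en-2-yl)-4H-chromen-4-one | C=CC(C)(C)c1c(O)cc(O)c2c(=O)c(O)c(-c3ccc(O)cc3)oc12 | target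

Total step count: 8. Longest linear sequence: 7 steps (1, 2, 4, 5, 6, 7, 8).

**Steps most likely to fail**

**Step 6.** Several processes could compete with closure:
- trifluoroacetylation of ring A at C6 or of the enol ether;
- decarboxylation of 11 before closure;
- acid-induced reaction of the vinyl group with participation of the electron-rich ring;
- ipso attack at C8 with loss of the allyl cation.

The fallback sets out from phenol 5 and acetylide 8 and comes back at 13. It makes the C4–C4a bond first, under basic conditions. Phenol 5 is formylated at its only free ortho carbon with MgCl2, Et3N and paraformaldehyde in MeCN at reflux (Casnati–Skattebøl formylation). This should give 4,6-bis(benzyloxy)-2-hydroxy-3-(2-methylbut-3-en-2-yl)benzaldehyde F1. An excess of lithium acetylide 8 in THF at −78 °C adds to the aldehyde to give racemic 1-[4,6-bis(benzyloxy)-2-hydroxy-3-(2-methylbut-3-en-2-yl)phenyl]-3-[4-(benzyloxy)phenyl]prop-2-yn-1-ol F2. This alcohol is oxidised without delay with MnO2 in CH2Cl2 to 1-[4,6-bis(benzyloxy)-2-hydroxy-3-(2-methylbut-3-en-2-yl)phenyl]-3-[4-(benzyloxy)phenyl]prop-2-yn-1-one F3. Catalytic DMAP in DMF then closes O1–C2 by a 6-endo-dig oxa-Michael addition to 13.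

**Step 2.** Four processes could erode the ortho product at 190 °C:
- the Cope shift of dienone 4 to the para carbon;
- thermal loss of isoprene from 3;
- an onward abnormal Claisen rearrangement of the free phenol;
- ring closure of the phenol on the vinyl group.

The fallback sets out from 3 and comes back at 5. The rearrangement is run in PhNEt2 with butyric anhydride, so that the phenol is acylated as soon as it forms. It is then isolated as 3,5-bis(benzyloxy)-2-(2-methylbut-3-en-2-yl)phenyl butanoate F4, which has no O–H left for the secondary reactions. Methanolysis with catalytic K2CO3 in MeOH at room temperature then releases 5.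

**Step 8.** The freed 7-OH or HCl could add across the vinyl group during cleavage or on warming. Incomplete cleavage of the 4′-ether is also possible.

The fallback sets out from 16 and comes back at 17. The benzyl groups are removed by SN2 attack of NaSEt at the benzylic carbons in DMF at 110 °C. Every phenol is then released as its phenoxide and no acid is present until a cold, brief acidification. No compound outside the list is made (F0).

**Further compounds**
F1 | step 6 | 4,6-bis(benzyloxy)-2-hydroxy-3-(2-methylbut-3-en-2-yl)benzaldehyde | C=CC(C)(C)c1c(O)c(C=O)c(OCc2ccccc2)cc1OCc1ccccc1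
F2 | step 6 | 1-[4,6-bis(benzyloxy)-2-hydroxy-3-(2-methylbut-3-en-2-yl)phenyl]-3-[4-(benzyloxy)phenyl]prop-2-yn-1-ol (racemic) | C=CC(C)(C)c1c(O)c(C(O)C#Cc2ccc(OCc3ccccc3)cc2)c(OCc2ccccc2)cc1OCc1ccccc1
F3 | step 6 | 1-[4,6-bis(benzyloxy)-2-hydroxy-3-(2-methylbut-3-en-2-yl)phenyl]-3-[4-(benzyloxy)phenyl]prop-2-yn-1-one | C=CC(C)(C)c1c(O)c(C(=O)C#Cc2ccc(OCc3ccccc3)cc2)c(OCc2ccccc2)cc1OCc1ccccc1
F4 | step 2 | 3,5-bis(benzyloxy)-2-(2-methylbut-3-en-2-yl)phenyl butanoate | C=CC(C)(C)c1c(OC(=O)CCC)cc(OCc2ccccc2)cc1OCc1ccccc1
F0 | step 8 | none | none
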